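**The pitfall.** Target is a poor gauge of this flask's progress: in Monday's run, which is this flask followed so far, it reads 6 % at 20.0 min, while 16.0 % of the electrophile has reacted. So I follow the electrophile itself.

in all of them: protonated nucleophile 1.35 M; gas 160 mM (held)

|  | electrophile | remark | time |
|---|---|---|---|
| Monday's | 1.5 M | the very flask that is asked about, followed so far |  |
| Tuesday's | 1 M | run made earlier |  |
| flask | 1.5 M |  | 50 min |

- Monday's (time / min: electrophile / %, target / %): 1.50: 97, 6; 4.00: 95, 2; 8.00: 89, 6; 20.0: 84, 6
- Tuesday's (time / min: electrophile / %, target / %): 8.00: 89, 4; 20.0: 85, 7; 25.0: 80, 8; 40.0: 72, 5

(standard deviation of a reading: 2 percentage points)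

1. part of the electrophile that has reacted at 50 min
2. share of the unused nucleophile that is free and not bound as protonated nucleophile, at 50 min

- the numbers in the tables scatter by 2 percentage points (one standard deviation)
- at the start none of the gas is in solution
- the earlier runs do not show how much of nucleophile is bound; that part of a forecast is a guess

**Electrophile charge.** By hand, a loss proportional to the electrophile leaves the percentage reacted independent of the charge. The runs agree within their scatter: from 1.5 M and 1 M they read 89 % and 89 % left at 8.00 min, then 84 % and 85 % at 20.0 min. I therefore treat the loss as pseudo-first-order.

**Time.** Tuesday's last reading gives 84.4 min for the electrophile half-life, the time in which the electrophile left falls to half under a first-order loss. Over 50 min, that makes my reckoning 33.7 % reacted.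

**Nucleophile, gas.** By hand, more protonated nucleophile should shorten the half-life, but both runs hold 1.35 M of it and 160 mM of gas, so the readings cannot test either setting.

**The forecast.** It gives 34 % reacted and a free share of 12 %, which it calls a guess, reasoning that “consumption looks first order in electrophile”.

**The result.** The flask gives 32.5 % reacted at 50 min, which reckoned as a first-order loss is a half-life of 88.2 min, and a free share of 2.47 %, 9.5 percentage points below the forecast, with 0.263 M of acid set free beside 0.0250 M of nucleophile at that time. The neighbour flask at 2.5 M of electrophile, where my half-life reckons 33.7 %, gives 27.7 %, which reckoned the same way is a half-life of 107 min.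

    electrophile + nucleophile → acid set free + target (k = 0.00280 /M/s)
    nucleophile + acid set free ⇌ protonated nucleophile, settled at all times (K = 150 /M)
    acid set free + free base ⇌ salt of the base (K = 15000 /M, k = 0.00400 /M/s)
    gas ⇌ free base, rate k4*(csat - [free base]) (kL = 0.0160 /s)
    electrophile + target → side product (k = 8.30 × 10⁻⁴ /M/s)
    target → over-reaction product (k = 0.00100 /s)

**What ran.** By 5.00 min this flask held 0.153 M of free base from the gas, 0.0464 M of nucleophile and 3.56 % of target. From then to 50.0 min, free base stood near 0.150 M while the salt of the base grew from 0.0216 M to 0.439 M, and target, 2.72 % at the end, passed on to side product, which reached 19.9 % with both its electrophile units counted, and to over-reaction product, which reached 9.86 %.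

(The runs were generated by integration from invented constants; noise was put on by code.)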